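**Retrosynthetic overview**
- Glicophenone ⇒ four O–Si cleavages and an enamine hydrolysis ⇒ (E)-α-morpholinostilbene. The key disconnection is the C–N bond at the future carbonyl carbon, made by regioselective CuH hydroamination of the persilylated diarylalkyne.
- Diarylalkyne ⇒ Sonogashira coupling of a ring-B arylacetylene with 4-bromoresorcinol bis-TBS ether.
- Ring-B arylacetylene ⇒ one-carbon homologation of the pentasubstituted benzaldehyde.
- That aldehyde ⇒ O-methylation of its only free OH (chelated, next to the prenyl group) ⇐ selective 4,6-bis-silylation ⇐ C-prenylation of C2v-symmetric 2,4,6-trihydroxybenzaldehyde.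
- No ring is formed. Both benzene rings are bought.

Assumption: the target has no stereocentre and no stereogenic C=C, so it is one achiral compound and nothing has to be set.

**Step 1**
Reactants: 1 2,4,6-trihydroxybenzaldehyde; 2 prenyl bromide (1-bromo-3-methylbut-2-ene)
Product: 3 2,4,6-trihydroxy-3-(3-methylbut-2-en-1-yl)benzaldehyde
Conditions: KOH (1.1 equiv), H2O, 0 °C → rt, 2 (1.0 equiv) added dropwise; then pH 4
Reagents that add atoms: none
Why: Phenolate C-alkylation (SN2 at the primary carbon of prenyl bromide) is favoured in water because the phenoxide oxygens are hydrogen-bonded, and the two free ring CH positions of symmetric 1 are equivalent, so only one mono-C-prenyl isomer can form.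

**Step 2**
Reactants: 3 2,4,6-trihydroxy-3-(3-methylbut-2-en-1-yl)benzaldehyde
Product: 4 2-hydroxy-3-(3-methylbut-2-en-1-yl)-4,6-bis(triisopropylsilyloxy)benzaldehyde
Conditions: TIPSCl (2.2 equiv), imidazole (5 equiv), DMF, 0 °C → rt
Reagents that add atoms: triisopropylsilyl chloride, CC(C)[Si](Cl)(C(C)C)C(C)C
Why: In this site-selective O-silylation the bulky silyl chloride takes the unchelated 4-OH and the less hindered 6-OH, while the 2-OH, wedged between prenyl and CHO and hydrogen-bonded to the carbonyl, stays free.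

**Step 3**
Reactants: 4 2-hydroxy-3-(3-methylbut-2-en-1-yl)-4,6-bis(triisopropylsilyloxy)benzaldehyde
Product: 5 2-methoxy-3-(3-methylbut-2-en-1-yl)-4,6-bis(triisopropylsilyloxy)benzaldehyde
Conditions: MeOH (3 equiv), PPh3, DIAD (1.5 equiv each), THF, 0 °C → rt
Reagents that add atoms: methanol, CO
Why: In this Mitsunobu etherification the only free, acidic salicylaldehyde-type phenol attacks the phosphonium-activated methyl group under neutral conditions that leave the activated aryl silyl ethers, the aldehyde and the prenyl group untouched.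

**Step 4**
Reactants: 5 2-methoxy-3-(3-methylbut-2-en-1-yl)-4,6-bis(triisopropylsilyloxy)benzaldehyde
Product: 6 1-ethynyl-2-methoxy-3-(3-methylbut-2-en-1-yl)-4,6-bis(triisopropylsilyloxy)benzene
Conditions: TMSCHN2 (1.3 equiv), n-BuLi (1.3 equiv), THF, −78 °C; then 5, −78 °C → rt; H2O
Reagents that add atoms: (trimethylsilyl)diazomethane, C[Si](C)(C)C=[N+]=[N-]
Why: In this Colvin homologation, addition to the aldehyde, Peterson-type loss of TMSOLi, loss of N2 and a 1,2-H shift of the alkylidene carbene give the terminal alkyne, and the bulky TIPS group resists migration to the transient alkoxide.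

**Step 5**
Reactants: 7 4-bromoresorcinol
Product: 8 1-bromo-2,4-bis(tert-butyldimethylsilyloxy)benzene
Conditions: TBSCl (2.4 equiv), imidazole (5 equiv), DMF, rt
Reagents that add atoms: tert-butyldimethylsilyl chloride, CC(C)(C)[Si](C)(C)Cl
Why: Exhaustive phenol silylation masks both OH groups, so no benzofuran can form once the ortho-alkyne is in place.

**Step 6**
Reactants: 6 1-ethynyl-2-methoxy-3-(3-methylbut-2-en-1-yl)-4,6-bis(triisopropylsilyloxy)benzene; 8 1-bromo-2,4-bis(tert-butyldimethylsilyloxy)benzene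
Product: 9 1-[2,4-bis(tert-butyldimethylsilyloxy)phenyl]-2-[2-methoxy-3-(3-methylbut-2-en-1-yl)-4,6-bis(triisopropylsilyloxy)phenyl]ethyne
Conditions: PdCl2(PhCN)2 (3 mol %), P(t-Bu)3·HBF4 (6 mol %), CuI (2 mol %), i-Pr2NH (2 equiv), dioxane (degassed), rt → 45 °C
Reagents that add atoms: none
Why: In this Sonogashira coupling the electron-rich bulky phosphine allows oxidative addition of the electron-rich aryl bromide near room temperature, and the di-ortho hindrance sits on the slim alkyne partner rather than on the halide.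

**Step 7 (key step)**
Reactants: 9 1-[2,4-bis(tert-butyldimethylsilyloxy)phenyl]-2-[2-methoxy-3-(3-methylbut-2-en-1-yl)-4,6-bis(triisopropylsilyloxy)phenyl]ethyne
Product: 12 glicophenone, via morpholine enamine 10 (not isolated), via tetrasilyl ketone 11 (not isolated)
Conditions: Cu(OAc)2 (5 mol %), (±)-DTBM-SEGPHOS (5.5 mol %), (MeO)2MeSiH (3 equiv), morpholin-4-yl benzoate (1.5 equiv), THF, 45 °C; then AcOH (8 equiv), H2O, rt; then TBAF (8 equiv), 0 °C → rt, under N2
Reagents that add atoms: morpholin-4-yl benzoate, O=C(ON1CCOCC1)c1ccccc1 (morpholine unit of 10 only); water, O (carbonyl oxygen of 11 and 12)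
Why: Proposed new method: ligated CuH should add syn across the unsymmetrical tolane with hydride going to the δ+ alkyne carbon next to the more electron-rich, di-ortho-substituted ring B and copper going to the carbon next to the less hindered, less electron-rich ring A; the vinylcopper is then aminated with retention by the N–O electrophile (new C–N bond, (E)-enamine), mild acid hydrolysis turns it into the ketone next to ring A (the opposite regiochemistry to π-acid or Brønsted-acid hydration), buffered fluoride removes all four aryl silyl groups without acid-induced chroman or benzofuran formation, and the unactivated trisubstituted prenyl alkene is inert to CuH; the closest known reaction type is CuH-catalysed hydroamination of aryl/alkyl and symmetrical diaryl alkynes with O-benzoylhydroxylamines, which has not been shown on an unsymmetrical, tri-ortho-oxygenated diarylalkyne or used to fix a deoxybenzoin carbonyl.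

**Compound list**
1 | 2,4,6-trihydroxybenzaldehyde | O=Cc1c(O)cc(O)cc1O | starting material
2 | prenyl bromide (1-bromo-3-methylbut-2-ene) | CC(C)=CCBr | starting material
3 | 2,4,6-trihydroxy-3-(3-methylbut-2-en-1-yl)benzaldehyde | O=Cc1c(O)c(CC=C(C)C)c(O)cc1O | intermediate
4 | 2-hydroxy-3-(3-methylbut-2-en-1-yl)-4,6-bis(triisopropylsilyloxy)benzaldehyde | O=Cc1c(O)c(CC=C(C)C)c(O[Si](C(C)C)(C(C)C)C(C)C)cc1O[Si](C(C)C)(C(C)C)C(C)C | intermediate
5 | 2-methoxy-3-(3-methylbut-2-en-1-yl)-4,6-bis(triisopropylsilyloxy)benzaldehyde | O=Cc1c(OC)c(CC=C(C)C)c(O[Si](C(C)C)(C(C)C)C(C)C)cc1O[Si](C(C)C)(C(C)C)C(C)C | intermediate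
6 | 1-ethynyl-2-methoxy-3-(3-methylbut-2-en-1-yl)-4,6-bis(triisopropylsilyloxy)benzene | C#Cc1c(OC)c(CC=C(C)C)c(O[Si](C(C)C)(C(C)C)C(C)C)cc1O[Si](C(C)C)(C(C)C)C(C)C | intermediate
7 | 4-bromoresorcinol | Oc1ccc(Br)c(O)c1 | starting material
8 | 1-bromo-2,4-bis(tert-butyldimethylsilyloxy)benzene | CC(C)(C)[Si](C)(C)Oc1ccc(Br)c(O[Si](C)(C)C(C)(C)C)c1 | intermediate
9 | 1-[2,4-bis(TBSO)phenyl]-2-[2-methoxy-3-prenyl-4,6-bis(TIPSO)phenyl]ethyne | COc1c(CC=C(C)C)c(O[Si](C(C)C)(C(C)C)C(C)C)cc(O[Si](C(C)C)(C(C)C)C(C)C)c1C#Cc1ccc(O[Si](C)(C)C(C)(C)C)cc1O[Si](C)(C)C(C)(C)C | intermediate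
10 | 4-{(E)-1-[2,4-bis(TBSO)phenyl]-2-[2-methoxy-3-prenyl-4,6-bis(TIPSO)phenyl]ethenyl}morpholine | COc1c(CC=C(C)C)c(O[Si](C(C)C)(C(C)C)C(C)C)cc(O[Si](C(C)C)(C(C)C)C(C)C)c1/C=C(/N1CCOCC1)c1ccc(O[Si](C)(C)C(C)(C)C)cc1O[Si](C)(C)C(C)(C)C | intermediate
11 | 1-[2,4-bis(TBSO)phenyl]-2-[2-methoxy-3-prenyl-4,6-bis(TIPSO)phenyl]ethan-1-one | COc1c(CC=C(C)C)c(O[Si](C(C)C)(C(C)C)C(C)C)cc(O[Si](C(C)C)(C(C)C)C(C)C)c1CC(=O)c1ccc(O[Si](C)(C)C(C)(C)C)cc1O[Si](C)(C)C(C)(C)C | intermediate
12 | glicophenone, 1-(2,4-dihydroxyphenyl)-2-[4,6-dihydroxy-2-methoxy-3-(3-methylbut-2-en-1-yl)phenyl]ethan-1-one | COc1c(CC=C(C)C)c(O)cc(O)c1CC(=O)c1ccc(O)cc1O | target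

**Total step count:** 7
**Longest linear sequence:** 6 (steps 1, 2, 3, 4, 6, 7)

**Three steps most likely to fail**

1) Step 7 (the new step). Three ortho substituents may slow the CuH insertion, and the first variable to change would be a slimmer bisphosphine. Coordination of the ring-B OMe to copper could erode the regiochemistry. A slow amination could let the vinylcopper be protonated to the cis-stilbene. The fallback uses known chemistry, sets out from 9 and comes back at 11. Cp2ZrHCl-catalysed syn-hydroboration of 9 with pinacolborane (THF, rt → 40 °C) puts boron on the less hindered, more nucleophilic alkyne carbon next to ring A and gives the (Z)-vinylboronate F1. NaBO3·4H2O in THF/H2O then oxidises the C–B bond, and the enol tautomerises to 11, which is desilylated as in the last stage of step 7.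

2) Step 4. The aldehyde is flanked by OMe and OTIPS, so addition may be slow and some silyl migration to the alkoxide may still occur. The fallback sets out from 5 and comes back at 6. It avoids any alkoxide: Ramirez olefination (CBr4, PPh3, CH2Cl2, 0 °C) gives the gem-dibromoalkene F2. n-BuLi (2.2 equiv, THF, −78 °C, then H2O) completes the Corey–Fuchs sequence to 6.

3) Step 1. Over-prenylation, O-alkylation and dearomatised gem-diprenyl products can push the yield low. The fallback sets out from 1 and comes back at 4, and it also replaces the selectivity demand of step 2. Compound 1 is silylated first (TIPSCl 2.1 equiv, imidazole, DMF), and by symmetry this gives only the chelated salicylaldehyde F3. Pd(PPh3)4-catalysed O-allylation with tert-butyl 2-methylbut-3-en-2-yl carbonate (THF, rt) gives the 1,1-dimethylallyl aryl ether F4. An aromatic Claisen rearrangement (toluene, 110 °C) can only deliver the group, now as a normal prenyl, to the one free ortho carbon, which gives 4.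

**Further compounds**
F1 | step 7 | (Z)-2-{1-[2,4-bis(TBSO)phenyl]-2-[2-methoxy-3-prenyl-4,6-bis(TIPSO)phenyl]ethenyl}-4,4,5,5-tetramethyl-1,3,2-dioxaborolane | COc1c(CC=C(C)C)c(O[Si](C(C)C)(C(C)C)C(C)C)cc(O[Si](C(C)C)(C(C)C)C(C)C)c1/C=C(/B1OC(C)(C)C(C)(C)O1)c1ccc(O[Si](C)(C)C(C)(C)C)cc1O[Si](C)(C)C(C)(C)C
F2 | step 4 | 1-(2,2-dibromoethenyl)-2-methoxy-3-(3-methylbut-2-en-1-yl)-4,6-bis(triisopropylsilyloxy)benzene | COc1c(CC=C(C)C)c(O[Si](C(C)C)(C(C)C)C(C)C)cc(O[Si](C(C)C)(C(C)C)C(C)C)c1C=C(Br)Br
F3 | step 1 | 2-hydroxy-4,6-bis(triisopropylsilyloxy)benzaldehyde | O=Cc1c(O)cc(O[Si](C(C)C)(C(C)C)C(C)C)cc1O[Si](C(C)C)(C(C)C)C(C)C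
F4 | step 1 | 2-[(2-methylbut-3-en-2-yl)oxy]-4,6-bis(triisopropylsilyloxy)benzaldehyde | O=Cc1c(OC(C)(C)C=C)cc(O[Si](C(C)C)(C(C)C)C(C)C)cc1O[Si](C(C)C)(C(C)C)C(C)C
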